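The C45 side chain on C3 of the naphthoquinone (benzo ring A, quinone ring B) hides a meso unit: C7' and C11', separated by the C8'–C10' methylenes, carry mirror-related methyl stereocentres, so C6'–C12' maps onto meso-2,6-dimethylheptane-1,7-diol. Everything rests on telling its two enantiotopic CH2OH ends apart: a lipase with vinyl acetate acetylates only the C12' hydroxyl, fixing C7' and C11' in one operation. The precursor is the acyclic meso diol, cut from cis-2,6-dimethylcyclohexanone. The C6' end is then grown to an alkyne for carboalumination and coupling to the chloromethylquinone; the C12' end becomes a sulfone that is joined to a tail bromide built from geranylgeraniol and (R)-citronellol.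

Key step: step 5

Assumption: side-chain carbons are numbered C1' (on ring carbon C3) to C36'; ketone 1 is used as the pure cis isomer, and carbons bearing a phenylsulfonyl group (C12', C29') are carried as epimer mixtures because both sulfonyl groups are removed in step 20.

Step 1
Reactants: 1 cis-(2R,6S)-2,6-dimethylcyclohexan-1-one
Product: 3 cis-(2R,6S)-2,6-dimethylcycloheptan-1-one, via α-silyl ketone 2 (not isolated)
Conditions: Me3SiCHN2 (1.3 equiv), BF3·OEt2 (1.3 equiv), CH2Cl2, −78 → −30 °C; then 1 M HCl, THF, 0 °C → rt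
Reagents that add atoms: trimethylsilyldiazomethane, C[Si](C)(C)C=[N+]=[N-]
Why: Lewis-acid-promoted diazoalkane insertion (Tiffeneau–Demjanov-type ring expansion) can give only one constitution from the symmetrical ketone, the migrating CH(CH3) carbon keeps its configuration so the cis relationship is carried over, the bulky silyl group of 2 discourages a second insertion, and acid cleaves the C–Si bond through the C1–C7 enol without touching C2.

Step 2
Reactants: 3 cis-(2R,6S)-2,6-dimethylcycloheptan-1-one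
Product: 5 {[(3S,7R)-3,7-dimethylcyclohept-1-en-1-yl]oxy}trimethylsilane, via lithium enolate 4 (not isolated)
Conditions: LiN(iPr)2 (1.1 equiv), THF, −78 °C; then Me3SiCl, −78 → 0 °C
Reagents that add atoms: chlorotrimethylsilane, C[Si](C)(C)Cl
Why: Kinetic deprotonation by the hindered lithium amide takes a proton from the unsubstituted C7 methylene and not from the C2 methine, and O-silylation traps this less substituted enolate (kinetic silyl enol ether formation) without epimerising C2.

Step 3
Reactants: 5 {[(3S,7R)-3,7-dimethylcyclohept-1-en-1-yl]oxy}trimethylsilane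
Product: 7 (2R,6S)-7-hydroxy-2,6-dimethylheptanoic acid, via methoxy hydroperoxide 6 (not isolated)
Conditions: O3, CH2Cl2/MeOH (3:1), −78 °C; then NaBH4, −78 °C → rt; aq. HCl work-up
Reagents that add atoms: ozone, [O-][O+]=O; methanol, CO (kept only in 6)
Why: Criegee ozonolysis cleaves the electron-rich enol ether C=C, methanol traps the carbonyl oxide as 6, and borohydride reduction in the same flask turns the aldehyde-level carbon into CH2OH before the neighbouring methyl stereocentre can epimerise, while the silyl ester is solvolysed to the acid.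

Step 4
Reactants: 7 (2R,6S)-7-hydroxy-2,6-dimethylheptanoic acid
Product: 8 meso-(2R,6S)-2,6-dimethylheptane-1,7-diol
Conditions: LiAlH4, THF, 0 °C → reflux
Reagents that add atoms: none
Why: Hydride reduction of a carboxylic acid to the primary alcohol with LiAlH4 is standard and touches neither methyl-bearing centre, so the cis relationship of 1 appears as the meso relationship of 8.

Step 5
Reactants: 8 meso-(2R,6S)-2,6-dimethylheptane-1,7-diol; 9 vinyl acetate
Product: 10 (2S,6R)-7-hydroxy-2,6-dimethylheptyl acetate (acetate on C12', free hydroxyl on C6')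
Conditions: lipase from Pseudomonas fluorescens (Amano AK), 9 (5 equiv), t-BuOMe, 25 °C, run until a little diacetate appears; filtration
Reagents that add atoms: none
Why: The active-site serine of the lipase is acetylated by vinyl acetate (the enol leaving group tautomerises to acetaldehyde, so the transfer is irreversible), and the acyl-enzyme passes the acetyl group to one CH2OH of the diol, forming a single acyl C–O bond. The closest known reaction type is the lipase-catalysed transesterification that desymmetrises meso 2-methyl-branched diols. No ring is closed and no new stereogenic carbon is created; instead the chiral binding pocket is expected to select the hydroxymethyl group on the S-configured methyl centre, which makes the two existing centres non-equivalent and fixes C11' as S and C7' as R in 10. The step needs enantiotopic-group selectivity and mono- over bis-acylation, and the substrate secures the first through the methyl branch directly next to each CH2OH, the only element the enzyme has to read. Because the minor monoacetate enantiomer still carries the fast-reacting hydroxymethyl group, letting a little diacetate form should raise the enantiomeric purity of 10, whose configuration would be confirmed before use.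

Step 6
Reactants: 10 (2S,6R)-7-hydroxy-2,6-dimethylheptyl acetate
Product: 11 (2S,6R)-2,6-dimethyl-7-[(4-methylbenzenesulfonyl)oxy]heptyl acetate
Conditions: TsCl (1.2 equiv), Et3N, DMAP (cat.), CH2Cl2, 0 °C → rt
Reagents that add atoms: 4-methylbenzenesulfonyl chloride, Cc1ccc(cc1)S(Cl)(=O)=O
Why: Sulfonylation of the only free primary alcohol (tosylation) is chemoselective because the C12' oxygen is already an ester.

Step 7
Reactants: 11 (2S,6R)-2,6-dimethyl-7-[(4-methylbenzenesulfonyl)oxy]heptyl acetate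
Product: 12 (2R,6S)-7-hydroxy-2,6-dimethylheptyl 4-methylbenzenesulfonate
Conditions: K2CO3 (0.2 equiv), MeOH, 0 °C
Reagents that add atoms: none
Why: Carbonate-catalysed transesterification (Zemplén-type methanolysis) removes the acetate, while the β-branched primary tosylate should be inert to methanol at this temperature and closure to an eight-membered ether is not competitive.

Step 8
Reactants: 12 (2R,6S)-7-hydroxy-2,6-dimethylheptyl 4-methylbenzenesulfonate; 13 (4-bromobut-1-yn-1-yl)trimethylsilane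
Product: 15 (2S,6R)-2,6-dimethyl-11-(trimethylsilyl)undec-10-yn-1-ol, via Grignard reagent 14 (not isolated)
Conditions: 13, Mg, THF, 25 °C; then 12 (0.4 equiv relative to 14), Li2CuCl4 (5 mol%), THF, −78 → 0 °C
Reagents that add atoms: none
Why: Copper-catalysed sp3–sp3 coupling of a primary tosylate with an alkyl Grignard reagent (Kochi-type coupling) tolerates β-branching and a magnesium alkoxide, the first equivalent of 14 only deprotonating the hydroxyl, and it forms C5'–C6' at a CH2 carbon so C7' is not involved.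

Step 9
Reactants: 15 (2S,6R)-2,6-dimethyl-11-(trimethylsilyl)undec-10-yn-1-ol
Product: 16 [(6R,10S)-6,10-dimethyl-11-(phenylsulfanyl)undec-1-yn-1-yl]trimethylsilane
Conditions: PhSSPh, n-Bu3P, THF, 25 → 50 °C
Reagents that add atoms: diphenyl disulfide, c1ccc(cc1)SSc1ccccc1
Why: Hata thioetherification activates the primary alcohol as an alkoxyphosphonium ion that thiolate displaces by SN2 at the C12' methylene, leaving C11' untouched.

Step 10
Reactants: 16 [(6R,10S)-6,10-dimethyl-11-(phenylsulfanyl)undec-1-yn-1-yl]trimethylsilane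
Product: 17 [(6R,10S)-11-(benzenesulfonyl)-6,10-dimethylundec-1-yn-1-yl]trimethylsilane
Conditions: mCPBA (2.2 equiv), NaHCO3, CH2Cl2, 0 °C → rt
Reagents that add atoms: 3-chloroperoxybenzoic acid, OOC(=O)c1cccc(Cl)c1
Why: Peracid oxidation of a sulfide to the sulfone is fast, and the silyl alkyne, the only other functional group, is inert to the peracid at this temperature.

Step 11
Reactants: 18 (R)-citronellol
Product: 19 (3R)-3,7-dimethyloct-6-en-1-yl 4-methylbenzenesulfonate
Conditions: TsCl, Et3N, DMAP (cat.), CH2Cl2, 0 °C → rt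
Reagents that add atoms: 4-methylbenzenesulfonyl chloride, Cc1ccc(cc1)S(Cl)(=O)=O
Why: Tosylation of a primary alcohol does not affect the trisubstituted olefin or the C3 stereocentre.

Step 12
Reactants: 19 (3R)-3,7-dimethyloct-6-en-1-yl 4-methylbenzenesulfonate
Product: 20 {[(3R)-3,7-dimethyloct-6-en-1-yl]sulfonyl}benzene
Conditions: PhSO2Na, NaI (cat.), DMF, 60 °C
Reagents that add atoms: sodium benzenesulfinate, [Na+].[O-]S(=O)c1ccccc1
Why: SN2 displacement of the primary tosylate by sulfinate through sulfur (sulfinate S-alkylation) gives the sulfone directly and avoids any oxidant in the presence of the olefin.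

Step 13
Reactants: 21 all-E geranylgeraniol
Product: 22 tert-butyl(diphenyl){[(2E,6E,10E)-3,7,11,15-tetramethylhexadeca-2,6,10,14-tetraen-1-yl]oxy}silane
Conditions: TBDPSCl, imidazole, CH2Cl2, 0 °C → rt
Reagents that add atoms: tert-butyl(chloro)diphenylsilane, CC(C)(C)[Si](Cl)(c1ccccc1)c1ccccc1
Why: Imidazole-mediated silylation of the primary allylic alcohol gives an ether that is stable to the oxidation, bromination and carbanion steps that follow.

Step 14
Reactants: 22 tert-butyl(diphenyl){[(2E,6E,10E)-3,7,11,15-tetramethylhexadeca-2,6,10,14-tetraen-1-yl]oxy}silane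
Product: 23 (2E,6E,10E,14E)-16-[(tert-butyldiphenylsilyl)oxy]-2,6,10,14-tetramethylhexadeca-2,6,10,14-tetraen-1-ol
Conditions: SeO2 (0.2 equiv), t-BuOOH (3 equiv), salicylic acid (0.1 equiv), CH2Cl2, 0 °C → rt, partial conversion with recycling of 22; then NaBH4, MeOH, 0 °C
Reagents that add atoms: tert-butyl hydroperoxide, CC(C)(C)OO; selenium dioxide, O=[Se]=O
Why: Riley-type allylic oxidation (ene reaction, then [2,3]-sigmatropic shift) prefers the terminal isopropylidene and hydroxylates the methyl trans to the chain, giving the (E)-configured C28' alcohol, while internal olefins react more slowly and borohydride returns any over-oxidised enal to the same alcohol.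

Step 15
Reactants: 23 (2E,6E,10E,14E)-16-[(tert-butyldiphenylsilyl)oxy]-2,6,10,14-tetramethylhexadeca-2,6,10,14-tetraen-1-ol
Product: 24 {[(2E,6E,10E,14E)-16-bromo-3,7,11,15-tetramethylhexadeca-2,6,10,14-tetraen-1-yl]oxy}(tert-butyl)diphenylsilane
Conditions: CBr4, PPh3, CH2Cl2, −20 → 0 °C
Reagents that add atoms: tetrabromomethane, BrC(Br)(Br)Br
Why: The Appel reaction converts the primary allylic alcohol to the bromide under neutral conditions, so the silyl ether and the olefin geometries are preserved.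

Step 16
Reactants: 20 {[(3R)-3,7-dimethyloct-6-en-1-yl]sulfonyl}benzene; 24 {[(2E,6E,10E,14E)-16-bromo-3,7,11,15-tetramethylhexadeca-2,6,10,14-tetraen-1-yl]oxy}(tert-butyl)diphenylsilane
Product: 26 {[(2E,6E,10E,14E,19R)-17-(benzenesulfonyl)-3,7,11,15,19,23-hexamethyltetracosa-2,6,10,14,22-pentaen-1-yl]oxy}(tert-butyl)diphenylsilane, via lithiated sulfone 25 (not isolated)
Conditions: n-BuLi (1.05 equiv), THF, −78 °C; then 24, THF, −78 → −30 °C
Reagents that add atoms: none
Why: Alkylation of an α-sulfonyl carbanion with a primary allylic bromide (Julia-type sulfone alkylation) is a fast SN2 reaction that forms C28'–C29' without changing olefin geometry; the sulfonyl-bearing centre C29' forms unselectively and is removed later.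

Step 17
Reactants: 26 {[(2E,6E,10E,14E,19R)-17-(benzenesulfonyl)-3,7,11,15,19,23-hexamethyltetracosa-2,6,10,14,22-pentaen-1-yl]oxy}(tert-butyl)diphenylsilane
Product: 27 (2E,6E,10E,14E,19R)-17-(benzenesulfonyl)-3,7,11,15,19,23-hexamethyltetracosa-2,6,10,14,22-pentaen-1-ol
Conditions: Bu4NF, THF, 0 °C → rt
Reagents that add atoms: none
Why: Fluoride-mediated desilylation frees the C13' allylic alcohol and affects neither the sulfone nor the olefins.

Step 18
Reactants: 27 (2E,6E,10E,14E,19R)-17-(benzenesulfonyl)-3,7,11,15,19,23-hexamethyltetracosa-2,6,10,14,22-pentaen-1-ol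
Product: 28 {[(2E,6E,10E,14E,19R)-1-bromo-3,7,11,15,19,23-hexamethyltetracosa-2,6,10,14,22-pentaen-17-yl]sulfonyl}benzene
Conditions: PBr3 (0.4 equiv), Et2O, −10 → 0 °C; used crude
Reagents that add atoms: phosphorus tribromide, BrP(Br)Br
Why: Bromination of a primary prenyl-type allylic alcohol with PBr3 at low temperature, the standard way to farnesyl and geranylgeranyl bromides, proceeds without allylic transposition or E/Z change.

Step 19
Reactants: 17 [(6R,10S)-11-(benzenesulfonyl)-6,10-dimethylundec-1-yn-1-yl]trimethylsilane; 28 {[(2E,6E,10E,14E,19R)-1-bromo-3,7,11,15,19,23-hexamethyltetracosa-2,6,10,14,22-pentaen-17-yl]sulfonyl}benzene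
Product: 30 trimethyl[(6R,10S,13E,17E,21E,25E,30R)-11,28-bis(benzenesulfonyl)-6,10,14,18,22,26,30,34-octamethylpentatriaconta-13,17,21,25,33-pentaen-1-yn-1-yl]silane, via lithiated sulfone 29 (not isolated)
Conditions: n-BuLi (1.05 equiv), THF, −78 °C; then 28, THF, −78 → −30 °C
Reagents that add atoms: none
Why: The same sulfone alkylation joins C12' to C13'; the primary carbanion reacts with the allylic bromide faster than it can exchange a proton with the hindered secondary sulfone of 28, the silyl cap protects the alkyne, and C11' (β to sulfur) is not acidic.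

Step 20
Reactants: 30 trimethyl[(6R,10S,13E,17E,21E,25E,30R)-11,28-bis(benzenesulfonyl)-6,10,14,18,22,26,30,34-octamethylpentatriaconta-13,17,21,25,33-pentaen-1-yn-1-yl]silane
Product: 32 (6R,10S,13E,17E,21E,25E,30S)-6,10,14,18,22,26,30,34-octamethylpentatriaconta-13,17,21,25,33-pentaen-1-yne, via silyl alkyne 31 (not isolated)
Conditions: Na(Hg) (6%), Na2HPO4, THF/MeOH, −20 °C → rt; then K2CO3, MeOH, rt
Reagents that add atoms: none
Why: Reductive desulfonylation with sodium amalgam (Julia-type C–S cleavage by electron transfer and protonation) removes both non-allylic sulfonyl groups and with them the stereorandom centres C12' and C29', cannot shift the isolated olefins, and carbonate in methanol then cleaves the alkynyl C–Si bond.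

Step 21
Reactants: 33 menadione
Product: 34 2-(chloromethyl)-3-methylnaphthalene-1,4-dione
Conditions: aq. HCHO (37%), HCl (gas), AcOH, rt
Reagents that add atoms: formaldehyde, C=O; hydrogen chloride, Cl
Why: Acid-mediated chloromethylation at the only free position of quinone ring B (C3) is a known one-step entry to the chloromethylquinone.

Step 22
Reactants: 32 (6R,10S,13E,17E,21E,25E,30S)-6,10,14,18,22,26,30,34-octamethylpentatriaconta-13,17,21,25,33-pentaen-1-yne; 34 2-(chloromethyl)-3-methylnaphthalene-1,4-dione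
Product: 36 2-methyl-3-[(2E,7R,11S,14E,18E,22E,26E,31S)-3,7,11,15,19,23,27,31,35-nonamethylhexatriaconta-2,14,18,22,26,34-hexaen-1-yl]naphthalene-1,4-dione, via alkenylalane 35 (not isolated)
Conditions: Me3Al (2.5 equiv), Cp2ZrCl2 (0.25 equiv), ClCH2CH2Cl, 0 °C → rt; volatiles removed in vacuo; then 34, NiCl2(PPh3)2/n-BuLi (5 mol%, zerovalent nickel formed in the flask), THF, −20 °C → rt
Reagents that add atoms: trimethylaluminium, C[Al](C)C
Why: Zirconium-catalysed Negishi carboalumination adds CH3 and Al syn across the terminal alkyne with aluminium on the terminal carbon, which fixes the (E)-C2'=C3' olefin, and nickel-catalysed cross-coupling of the alkenylalane with the chloromethylquinone forms C1'–C2' with retention of geometry while the quinone carbonyls and the isolated olefins are left alone.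

Compound list
1 | cis-(2R,6S)-2,6-dimethylcyclohexan-1-one | C[C@H]1CCC[C@@H](C)C1=O | starting material
2 | (3S,7R)-3,7-dimethyl-2-(trimethylsilyl)cycloheptan-1-one (C2 epimers) | C[C@H]1CCC[C@@H](C)C(=O)C1[Si](C)(C)C | intermediate
3 | cis-(2R,6S)-2,6-dimethylcycloheptan-1-one | C[C@H]1CCC[C@@H](C)C(=O)C1 | intermediate
4 | lithium (3S,7R)-3,7-dimethylcyclohept-1-en-1-olate | C[C@H]1CCC[C@@H](C)C(O[Li])=C1 | intermediate
5 | {[(3S,7R)-3,7-dimethylcyclohept-1-en-1-yl]oxy}trimethylsilane | C[C@H]1CCC[C@@H](C)C(O[Si](C)(C)C)=C1 | intermediate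
6 | trimethylsilyl (2R,6S)-7-hydroperoxy-7-methoxy-2,6-dimethylheptanoate (C7 epimers) | COC(OO)[C@@H](C)CCC[C@@H](C)C(=O)O[Si](C)(C)C | intermediate
7 | (2R,6S)-7-hydroxy-2,6-dimethylheptanoic acid | OC[C@@H](C)CCC[C@@H](C)C(=O)O | intermediate
8 | meso-(2R,6S)-2,6-dimethylheptane-1,7-diol | OC[C@@H](C)CCC[C@@H](C)CO | intermediate
9 | vinyl acetate | CC(=O)OC=C | starting material
10 | (2S,6R)-7-hydroxy-2,6-dimethylheptyl acetate | CC(=O)OC[C@@H](C)CCC[C@@H](C)CO | intermediate
11 | (2S,6R)-2,6-dimethyl-7-[(4-methylbenzenesulfonyl)oxy]heptyl acetate | CC(=O)OC[C@@H](C)CCC[C@@H](C)COS(=O)(=O)c1ccc(C)cc1 | intermediate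
12 | (2R,6S)-7-hydroxy-2,6-dimethylheptyl 4-methylbenzenesulfonate | OC[C@@H](C)CCC[C@@H](C)COS(=O)(=O)c1ccc(C)cc1 | intermediate
13 | (4-bromobut-1-yn-1-yl)trimethylsilane | C[Si](C)(C)C#CCCBr | starting material
14 | [4-(trimethylsilyl)but-3-yn-1-yl]magnesium bromide | C[Si](C)(C)C#CCC[Mg]Br | intermediate
15 | (2S,6R)-2,6-dimethyl-11-(trimethylsilyl)undec-10-yn-1-ol | OC[C@@H](C)CCC[C@@H](C)CCCC#C[Si](C)(C)C | intermediate
16 | [(6R,10S)-6,10-dimethyl-11-(phenylsulfanyl)undec-1-yn-1-yl]trimethylsilane | c1ccccc1SC[C@@H](C)CCC[C@@H](C)CCCC#C[Si](C)(C)C | intermediate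
17 | [(6R,10S)-11-(benzenesulfonyl)-6,10-dimethylundec-1-yn-1-yl]trimethylsilane | O=S(=O)(c1ccccc1)C[C@@H](C)CCC[C@@H](C)CCCC#C[Si](C)(C)C | intermediate
18 | (R)-citronellol, (3R)-3,7-dimethyloct-6-en-1-ol | CC(C)=CCC[C@@H](C)CCO | starting material
19 | (3R)-3,7-dimethyloct-6-en-1-yl 4-methylbenzenesulfonate | CC(C)=CCC[C@@H](C)CCOS(=O)(=O)c1ccc(C)cc1 | intermediate
20 | {[(3R)-3,7-dimethyloct-6-en-1-yl]sulfonyl}benzene | CC(C)=CCC[C@@H](C)CCS(=O)(=O)c1ccccc1 | intermediate
21 | all-E geranylgeraniol, (2E,6E,10E)-3,7,11,15-tetramethylhexadeca-2,6,10,14-tetraen-1-ol | CC(C)=CCC/C(C)=C/CC/C(C)=C/CC/C(C)=C/CO | starting material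
22 | tert-butyl(diphenyl){[(2E,6E,10E)-3,7,11,15-tetramethylhexadeca-2,6,10,14-tetraen-1-yl]oxy}silane | CC(C)=CCC/C(C)=C/CC/C(C)=C/CC/C(C)=C/CO[Si](c1ccccc1)(c1ccccc1)C(C)(C)C | intermediate
23 | (2E,6E,10E,14E)-16-[(tert-butyldiphenylsilyl)oxy]-2,6,10,14-tetramethylhexadeca-2,6,10,14-tetraen-1-ol | OC/C(C)=C/CC/C(C)=C/CC/C(C)=C/CC/C(C)=C/CO[Si](c1ccccc1)(c1ccccc1)C(C)(C)C | intermediate
24 | {[(2E,6E,10E,14E)-16-bromo-3,7,11,15-tetramethylhexadeca-2,6,10,14-tetraen-1-yl]oxy}(tert-butyl)diphenylsilane | BrC/C(C)=C/CC/C(C)=C/CC/C(C)=C/CC/C(C)=C/CO[Si](c1ccccc1)(c1ccccc1)C(C)(C)C | intermediate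
25 | [(3R)-1-(benzenesulfonyl)-3,7-dimethyloct-6-en-1-yl]lithium | CC(C)=CCC[C@@H](C)CC([Li])S(=O)(=O)c1ccccc1 | intermediate
26 | {[(2E,6E,10E,14E,19R)-17-(benzenesulfonyl)-3,7,11,15,19,23-hexamethyltetracosa-2,6,10,14,22-pentaen-1-yl]oxy}(tert-butyl)diphenylsilane (C17 epimers) | CC(C)=CCC[C@@H](C)CC(S(=O)(=O)c1ccccc1)C/C(C)=C/CC/C(C)=C/CC/C(C)=C/CC/C(C)=C/CO[Si](c1ccccc1)(c1ccccc1)C(C)(C)C | intermediate
27 | (2E,6E,10E,14E,19R)-17-(benzenesulfonyl)-3,7,11,15,19,23-hexamethyltetracosa-2,6,10,14,22-pentaen-1-ol (C17 epimers) | CC(C)=CCC[C@@H](C)CC(S(=O)(=O)c1ccccc1)C/C(C)=C/CC/C(C)=C/CC/C(C)=C/CC/C(C)=C/CO | intermediate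
28 | {[(2E,6E,10E,14E,19R)-1-bromo-3,7,11,15,19,23-hexamethyltetracosa-2,6,10,14,22-pentaen-17-yl]sulfonyl}benzene (C17 epimers) | CC(C)=CCC[C@@H](C)CC(S(=O)(=O)c1ccccc1)C/C(C)=C/CC/C(C)=C/CC/C(C)=C/CC/C(C)=C/CBr | intermediate
29 | [(2S,6R)-1-(benzenesulfonyl)-2,6-dimethyl-11-(trimethylsilyl)undec-10-yn-1-yl]lithium | [Li]C([C@@H](C)CCC[C@@H](C)CCCC#C[Si](C)(C)C)S(=O)(=O)c1ccccc1 | intermediate
30 | trimethyl[(6R,10S,13E,17E,21E,25E,30R)-11,28-bis(benzenesulfonyl)-6,10,14,18,22,26,30,34-octamethylpentatriaconta-13,17,21,25,33-pentaen-1-yn-1-yl]silane (C11 and C28 epimers) | CC(C)=CCC[C@@H](C)CC(S(=O)(=O)c1ccccc1)C/C(C)=C/CC/C(C)=C/CC/C(C)=C/CC/C(C)=C/CC(S(=O)(=O)c1ccccc1)[C@@H](C)CCC[C@@H](C)CCCC#C[Si](C)(C)C | intermediate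
31 | trimethyl[(6R,10S,13E,17E,21E,25E,30S)-6,10,14,18,22,26,30,34-octamethylpentatriaconta-13,17,21,25,33-pentaen-1-yn-1-yl]silane | CC(C)=CCC[C@@H](C)CCC/C(C)=C/CC/C(C)=C/CC/C(C)=C/CC/C(C)=C/CC[C@@H](C)CCC[C@@H](C)CCCC#C[Si](C)(C)C | intermediate
32 | (6R,10S,13E,17E,21E,25E,30S)-6,10,14,18,22,26,30,34-octamethylpentatriaconta-13,17,21,25,33-pentaen-1-yne | CC(C)=CCC[C@@H](C)CCC/C(C)=C/CC/C(C)=C/CC/C(C)=C/CC/C(C)=C/CC[C@@H](C)CCC[C@@H](C)CCCC#C | intermediate
33 | menadione, 2-methylnaphthalene-1,4-dione | CC1=CC(=O)c2ccccc2C1=O | starting material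
34 | 2-(chloromethyl)-3-methylnaphthalene-1,4-dione | CC1=C(CCl)C(=O)c2ccccc2C1=O | intermediate
35 | dimethyl[(1E,6R,10S,13E,17E,21E,25E,30S)-2,6,10,14,18,22,26,30,34-nonamethylpentatriaconta-1,13,17,21,25,33-hexaen-1-yl]alumane | CC(C)=CCC[C@@H](C)CCC/C(C)=C/CC/C(C)=C/CC/C(C)=C/CC/C(C)=C/CC[C@@H](C)CCC[C@@H](C)CCC/C(C)=C/[Al](C)C | intermediate
36 | 2-methyl-3-[(2E,7R,11S,14E,18E,22E,26E,31S)-3,7,11,15,19,23,27,31,35-nonamethylhexatriaconta-2,14,18,22,26,34-hexaen-1-yl]naphthalene-1,4-dione | CC(C)=CCC[C@@H](C)CCC/C(C)=C/CC/C(C)=C/CC/C(C)=C/CC/C(C)=C/CC[C@@H](C)CCC[C@@H](C)CCC/C(C)=C/CC1=C(C)C(=O)c2ccccc2C1=O | target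

Total step count: 22.
Longest linear sequence: 13 steps (steps 1–10, 19, 20 and 22, from 1 to 36).

Steps most likely to fail

1. Step 5. The lipase may discriminate poorly between the two enantiotopic hydroxymethyl groups, or acylate the opposite one, or over-acylate. The fallback sets out from 8 and returns at 16. Diol 8 would be peracetylated (Ac2O, pyridine) to (2R,6S)-2,6-dimethylheptane-1,7-diyl diacetate F1, and a hydrolase in aqueous phosphate buffer would remove one acetate, a hydrolytic desymmetrisation whose preference for the same hydroxymethyl group leads to the enantiomeric monoacetate (2R,6S)-7-hydroxy-2,6-dimethylheptyl acetate F2 with the free hydroxyl on C12'. The two ends would then be processed in the opposite order: PhSSPh/n-Bu3P to (2R,6S)-2,6-dimethyl-7-(phenylsulfanyl)heptyl acetate F3, K2CO3/MeOH to (2R,6S)-2,6-dimethyl-7-(phenylsulfanyl)heptan-1-ol F4, TsCl/Et3N to (2R,6S)-2,6-dimethyl-7-(phenylsulfanyl)heptyl 4-methylbenzenesulfonate F5, and Li2CuCl4-catalysed coupling with Grignard reagent 14 to sulfide 16. The same sequence from F2 applies if the acylation of step 5 itself turns out to favour F2.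

2. Step 14. The oxidation may attack internal allylic positions, over-oxidise to the enal or stall at low conversion. The fallback sets out from 22 and returns at 23, replacing allylic C–H oxidation by cleavage and olefination of the terminal olefin. NBS in THF/H2O should add selectively to the terminal isopropylidene to give (6E,10E,14E)-3-bromo-16-[(tert-butyldiphenylsilyl)oxy]-2,6,10,14-tetramethylhexadeca-6,10,14-trien-2-ol F6. K2CO3 in MeOH would close it to tert-butyl{[(2E,6E,10E)-13-(3,3-dimethyloxiran-2-yl)-3,7,11-trimethyltrideca-2,6,10-trien-1-yl]oxy}diphenylsilane F7, and HIO4 in THF/Et2O would cleave the epoxide to (4E,8E,12E)-14-[(tert-butyldiphenylsilyl)oxy]-4,8,12-trimethyltetradeca-4,8,12-trienal F8. An E-selective Wittig reaction with Ph3P=C(CH3)CO2Et would give ethyl (2E,6E,10E,14E)-16-[(tert-butyldiphenylsilyl)oxy]-2,6,10,14-tetramethylhexadeca-2,6,10,14-tetraenoate F9, and i-Bu2AlH reduction at −78 °C would deliver 23.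

3. Step 22. Carbometalation may be incomplete or regio-unselective, and the quinone may be reduced by the organoaluminium or by the low-valent nickel catalyst. The fallback sets out from 33 and from alkyne 32 (through 35) and returns at 36. Menadione 33 would be reduced (Na2S2O4) and O-methylated (Me2SO4, KOH) to 1,4-dimethoxy-2-methylnaphthalene F10 and chloromethylated (HCHO, HCl) to 2-(chloromethyl)-1,4-dimethoxy-3-methylnaphthalene F11. Alkenylalane 35 would be coupled with this robust benzylic chloride under Pd(PPh3)4 catalysis (zerovalent palladium) to 1,4-dimethoxy-2-methyl-3-[(2E,7R,11S,14E,18E,22E,26E,31S)-3,7,11,15,19,23,27,31,35-nonamethylhexatriaconta-2,14,18,22,26,34-hexaen-1-yl]naphthalene F12. Oxidative demethylation with (NH4)2Ce(NO3)6 in MeCN/H2O at 0 °C would then give 36.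

Further compounds
F1 | step 5 | (2R,6S)-2,6-dimethylheptane-1,7-diyl diacetate (meso) | CC(=O)OC[C@@H](C)CCC[C@@H](C)COC(C)=O
F2 | step 5 | (2R,6S)-7-hydroxy-2,6-dimethylheptyl acetate | OC[C@@H](C)CCC[C@@H](C)COC(C)=O
F3 | step 5 | (2R,6S)-2,6-dimethyl-7-(phenylsulfanyl)heptyl acetate | c1ccccc1SC[C@@H](C)CCC[C@@H](C)COC(C)=O
F4 | step 5 | (2R,6S)-2,6-dimethyl-7-(phenylsulfanyl)heptan-1-ol | c1ccccc1SC[C@@H](C)CCC[C@@H](C)CO
F5 | step 5 | (2R,6S)-2,6-dimethyl-7-(phenylsulfanyl)heptyl 4-methylbenzenesulfonate | c1ccccc1SC[C@@H](C)CCC[C@@H](C)COS(=O)(=O)c1ccc(C)cc1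
F6 | step 14 | (6E,10E,14E)-3-bromo-16-[(tert-butyldiphenylsilyl)oxy]-2,6,10,14-tetramethylhexadeca-6,10,14-trien-2-ol (racemic at C3) | CC(C)(O)C(Br)CC/C(C)=C/CC/C(C)=C/CC/C(C)=C/CO[Si](c1ccccc1)(c1ccccc1)C(C)(C)C
F7 | step 14 | tert-butyl{[(2E,6E,10E)-13-(3,3-dimethyloxiran-2-yl)-3,7,11-trimethyltrideca-2,6,10-trien-1-yl]oxy}diphenylsilane (racemic epoxide) | CC1(C)OC1CC/C(C)=C/CC/C(C)=C/CC/C(C)=C/CO[Si](c1ccccc1)(c1ccccc1)C(C)(C)C
F8 | step 14 | (4E,8E,12E)-14-[(tert-butyldiphenylsilyl)oxy]-4,8,12-trimethyltetradeca-4,8,12-trienal | O=CCC/C(C)=C/CC/C(C)=C/CC/C(C)=C/CO[Si](c1ccccc1)(c1ccccc1)C(C)(C)C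
F9 | step 14 | ethyl (2E,6E,10E,14E)-16-[(tert-butyldiphenylsilyl)oxy]-2,6,10,14-tetramethylhexadeca-2,6,10,14-tetraenoate | CCOC(=O)/C(C)=C/CC/C(C)=C/CC/C(C)=C/CC/C(C)=C/CO[Si](c1ccccc1)(c1ccccc1)C(C)(C)C
F10 | step 22 | 1,4-dimethoxy-2-methylnaphthalene | COc1cc(C)c(OC)c2ccccc12
F11 | step 22 | 2-(chloromethyl)-1,4-dimethoxy-3-methylnaphthalene | COc1c(CCl)c(C)c(OC)c2ccccc12
F12 | step 22 | 1,4-dimethoxy-2-methyl-3-[(2E,7R,11S,14E,18E,22E,26E,31S)-3,7,11,15,19,23,27,31,35-nonamethylhexatriaconta-2,14,18,22,26,34-hexaen-1-yl]naphthalene | CC(C)=CCC[C@@H](C)CCC/C(C)=C/CC/C(C)=C/CC/C(C)=C/CC/C(C)=C/CC[C@@H](C)CCC[C@@H](C)CCC/C(C)=C/Cc1c(C)c(OC)c2ccccc2c1OC
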